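**Retrosynthetic overview**
- The target is (2S)-2,3-dihydrorobustaflavone 5-methyl ether. The last step is acid removal of four MOM ethers from the (2S)-flavanone.
- Ring C of the flavanone (the O1–C2 bond and the only stereocentre) comes from an enantioselective 6-endo oxa-Michael cyclisation of a 2'-hydroxy-6'-methoxychalcone. This C–O bond formation is the key step.
- The chalcone comes from a Claisen–Schmidt condensation of a flavone-bearing biaryl aldehyde with 2'-hydroxy-6'-methoxy-4'-(methoxymethoxy)acetophenone.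
- The biaryl aldehyde comes from a one-pot borylation/Suzuki coupling of MOM-protected 3-bromo-4-hydroxybenzaldehyde with 6-iodo-apigenin 7,4'-di-MOM ether.
- Ring order: the flavone rings A, C and B are bought intact as apigenin; the only ring built is ring C of the flavanone, closed in the penultimate step.

Assumption: apigenin, 3-bromo-4-hydroxybenzaldehyde and 2',4'-dihydroxy-6'-methoxyacetophenone are taken as catalogue starting materials, and the biaryl axis (no descriptor in the SMILES) is taken as freely rotating.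

**Step 1**
Reactants: 1 apigenin
Product: 2 5-hydroxy-7-(methoxymethoxy)-2-[4-(methoxymethoxy)phenyl]-4H-chromen-4-one
Conditions: MOMCl (2.3 equiv), K2CO3, acetone, 0 °C to rt
Reagents that add atoms: chloromethyl methyl ether (MOMCl), COCCl
Why: Williamson-type O-alkylation (MOM protection) takes the 7- and 4'-phenols, while the 5-OH, hydrogen-bonded to the C-4 carbonyl, stays free.

**Step 2**
Reactants: 2 5-hydroxy-7-(methoxymethoxy)-2-[4-(methoxymethoxy)phenyl]-4H-chromen-4-one
Product: 3 5-hydroxy-6-iodo-7-(methoxymethoxy)-2-[4-(methoxymethoxy)phenyl]-4H-chromen-4-one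
Conditions: BnMe3N·ICl2 (1.1 equiv), CaCO3, CH2Cl2/MeOH 5:2, rt
Reagents that add atoms: benzyltrimethylammonium dichloroiodate, C[N+](C)(C)Cc1ccccc1.Cl[I-]Cl
Why: Electrophilic aromatic iodination of a 5-hydroxy-7-alkoxyflavone goes to C-6, ortho to the free chelated phenol, and not to C-8, and CaCO3 scavenges HCl so the MOM ethers survive.

**Step 3**
Reactants: 4 3-bromo-4-hydroxybenzaldehyde
Product: 5 3-bromo-4-(methoxymethoxy)benzaldehyde
Conditions: MOMCl (1.3 equiv), K2CO3, acetone, rt
Reagents that add atoms: chloromethyl methyl ether (MOMCl), COCCl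
Why: Williamson-type MOM protection of the acidic para-formyl phenol, which keeps the aldehyde electrophilic in the later aldol step.

**Step 4**
Reactants: 5 3-bromo-4-(methoxymethoxy)benzaldehyde; 3 5-hydroxy-6-iodo-7-(methoxymethoxy)-2-[4-(methoxymethoxy)phenyl]-4H-chromen-4-one
Product: 7 3-{5-hydroxy-7-(methoxymethoxy)-2-[4-(methoxymethoxy)phenyl]-4-oxo-4H-chromen-6-yl}-4-(methoxymethoxy)benzaldehyde, via pinacol boronate 6 (not isolated)
Conditions: 5 (1.5 equiv), B2pin2 (1.5 equiv), Pd2(dba)3 (2 mol%), XPhos (2-dicyclohexylphosphino-2',4',6'-triisopropylbiphenyl, 8 mol%), KOAc, 1,4-dioxane, 100 °C; then 3 (1.0 equiv), K3PO4 (3 M aq), 100 °C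
Reagents that add atoms: bis(pinacolato)diboron, CC1(C)OB(OC1(C)C)B1OC(C)(C)C(C)(C)O1 (its Bpin group is carried only by intermediate 6 and is lost again in 7)
Why: One-pot Miyaura borylation then Suzuki–Miyaura coupling, in which acetate allows only borylation of the bromide and aqueous phosphate then switches on transmetallation to the aryl–palladium iodide from 3, with the bulky biarylphosphine handling the tri-ortho-substituted biaryl.

**Step 5**
Reactants: 8 1-(2,4-dihydroxy-6-methoxyphenyl)ethan-1-one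
Product: 9 1-[2-hydroxy-6-methoxy-4-(methoxymethoxy)phenyl]ethan-1-one
Conditions: MOMCl (1.1 equiv), K2CO3, acetone, 0 °C to rt
Reagents that add atoms: chloromethyl methyl ether (MOMCl), COCCl
Why: Selective Williamson-type MOM protection of the para-hydroxyl, because the ortho-hydroxyl is tied up in a hydrogen bond to the acetyl carbonyl.

**Step 6**
Reactants: 7 3-{5-hydroxy-7-(methoxymethoxy)-2-[4-(methoxymethoxy)phenyl]-4-oxo-4H-chromen-6-yl}-4-(methoxymethoxy)benzaldehyde; 9 1-[2-hydroxy-6-methoxy-4-(methoxymethoxy)phenyl]ethan-1-one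
Product: 11 (E)-1-[2-hydroxy-6-methoxy-4-(methoxymethoxy)phenyl]-3-[3-{5-hydroxy-7-(methoxymethoxy)-2-[4-(methoxymethoxy)phenyl]-4-oxo-4H-chromen-6-yl}-4-(methoxymethoxy)phenyl]prop-2-en-1-one, via aldol adduct 10 (not isolated)
Conditions: 9 (1.2 equiv), KOH (50% aq, 10 equiv), EtOH/THF, 0 °C to rt, 24–36 h; AcOH to pH 5–6 at 0 °C; chromatography to remove any flavanone
Reagents that add atoms: none
Why: Claisen–Schmidt (crossed aldol) condensation of the ketone enolate with the non-enolisable aldehyde, followed by E1cB loss of water to the (E)-enone; as phenoxides the 2'-hydroxychalcone does not cyclise and the 5-hydroxyflavone resists hydroxide attack.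

**Step 7**
Reactants: 11 (E)-1-[2-hydroxy-6-methoxy-4-(methoxymethoxy)phenyl]-3-[3-{5-hydroxy-7-(methoxymethoxy)-2-[4-(methoxymethoxy)phenyl]-4-oxo-4H-chromen-6-yl}-4-(methoxymethoxy)phenyl]prop-2-en-1-one
Product: 12 (2S)-2-[3-{5-hydroxy-7-(methoxymethoxy)-2-[4-(methoxymethoxy)phenyl]-4-oxo-4H-chromen-6-yl}-4-(methoxymethoxy)phenyl]-5-methoxy-7-(methoxymethoxy)-2,3-dihydro-4H-chromen-4-one
Conditions: 1-[3,5-bis(trifluoromethyl)phenyl]-3-[3,3-dimethyl-1-{[tris(4-methoxyphenyl)-λ5-phosphanylidene]amino}butan-2-yl]thiourea (10 mol%, as whichever enantiomer delivers the S flavanone), toluene/THF 4:1, 0.05 M, −20 °C, 48 h; AcOH quench at −20 °C at about 90% conversion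
Reagents that add atoms: none
Why: Proposed new method: a bifunctional iminophosphorane–thiourea superbase has not been used to cyclise a plain, ester-free 2'-hydroxychalcone to a flavanone; here the iminophosphorane deprotonates the 2'-OH (the chelated flavone 5-OH only exchanges protons and cannot cyclise), the phenoxide stays ion-paired to the chiral iminophosphonium while the thiourea N–H bonds bind the enone carbonyl, which the 6'-OMe group has twisted out of the aryl plane so the aroyl ring can rotate and deliver the phenoxide oxygen to one face of C-β in a 6-endo-trig oxa-Michael addition that sets C-2 as S, and the enolate is then protonated by the iminophosphonium N–H; because the catalyst rests as the weakly basic phenoxide salt while chalcone remains, retro-Michael racemisation (which needs C-3 deprotonation) is suppressed at −20 °C if the run is quenched before full conversion; the closest known reaction types are the iminophosphorane-catalysed enantioselective intramolecular oxa-Michael addition of alcohols to unsaturated esters and amides and the cinchona-thiourea cyclisation of ester-activated alkylidene β-ketoesters to flavanones; the facial sense cannot be predicted, so it is checked by CD and chiral HPLC on the first run and the enantiomer of the tert-leucine-derived catalyst is chosen so that 12 is formed.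

**Step 8**
Reactants: 12 (2S)-2-[3-{5-hydroxy-7-(methoxymethoxy)-2-[4-(methoxymethoxy)phenyl]-4-oxo-4H-chromen-6-yl}-4-(methoxymethoxy)phenyl]-5-methoxy-7-(methoxymethoxy)-2,3-dihydro-4H-chromen-4-one
Product: 13 5,7-dihydroxy-6-{2-hydroxy-5-[(2S)-7-hydroxy-5-methoxy-4-oxo-3,4-dihydro-2H-chromen-2-yl]phenyl}-2-(4-hydroxyphenyl)-4H-chromen-4-one
Conditions: HCl (0.5 M in MeOH), THF, 25–35 °C, monitored by chiral HPLC
Reagents that add atoms: none
Why: Acid-catalysed transacetalisation to methanol cleaves the four MOM acetals, leaves the aryl methyl ether intact, and cannot epimerise C-2 by enolisation, so the configuration set in step 7 is kept as long as acid-mediated ring opening is avoided by the mild temperature.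

**Compound list**
1 | apigenin, 5,7-dihydroxy-2-(4-hydroxyphenyl)-4H-chromen-4-one | O=c1cc(-c2ccc(O)cc2)oc2cc(O)cc(O)c12 | starting material
2 | 5-hydroxy-7-(methoxymethoxy)-2-[4-(methoxymethoxy)phenyl]-4H-chromen-4-one | O=c1cc(-c2ccc(OCOC)cc2)oc2cc(OCOC)cc(O)c12 | intermediate
3 | 5-hydroxy-6-iodo-7-(methoxymethoxy)-2-[4-(methoxymethoxy)phenyl]-4H-chromen-4-one | O=c1cc(-c2ccc(OCOC)cc2)oc2cc(OCOC)c(I)c(O)c12 | intermediate
4 | 3-bromo-4-hydroxybenzaldehyde | O=Cc1ccc(O)c(Br)c1 | starting material
5 | 3-bromo-4-(methoxymethoxy)benzaldehyde | O=Cc1ccc(OCOC)c(Br)c1 | intermediate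
6 | 4-(methoxymethoxy)-3-(4,4,5,5-tetramethyl-1,3,2-dioxaborolan-2-yl)benzaldehyde (pinacol boronate, not isolated) | O=Cc1ccc(OCOC)c(B2OC(C)(C)C(C)(C)O2)c1 | intermediate
7 | 3-{5-hydroxy-7-(methoxymethoxy)-2-[4-(methoxymethoxy)phenyl]-4-oxo-4H-chromen-6-yl}-4-(methoxymethoxy)benzaldehyde | O=Cc1ccc(OCOC)c(-c2c(OCOC)cc3oc(-c4ccc(OCOC)cc4)cc(=O)c3c2O)c1 | intermediate
8 | 1-(2,4-dihydroxy-6-methoxyphenyl)ethan-1-one (2',4'-dihydroxy-6'-methoxyacetophenone) | CC(=O)c1c(O)cc(O)cc1OC | starting material
9 | 1-[2-hydroxy-6-methoxy-4-(methoxymethoxy)phenyl]ethan-1-one | CC(=O)c1c(O)cc(OCOC)cc1OC | intermediate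
10 | racemic 3-hydroxy-1-[2-hydroxy-6-methoxy-4-(methoxymethoxy)phenyl]-3-[3-{5-hydroxy-7-(methoxymethoxy)-2-[4-(methoxymethoxy)phenyl]-4-oxo-4H-chromen-6-yl}-4-(methoxymethoxy)phenyl]propan-1-one (aldol adduct, not isolated) | COc1cc(OCOC)cc(O)c1C(=O)CC(O)c1ccc(OCOC)c(-c2c(OCOC)cc3oc(-c4ccc(OCOC)cc4)cc(=O)c3c2O)c1 | intermediate
11 | (E)-1-[2-hydroxy-6-methoxy-4-(methoxymethoxy)phenyl]-3-[3-{5-hydroxy-7-(methoxymethoxy)-2-[4-(methoxymethoxy)phenyl]-4-oxo-4H-chromen-6-yl}-4-(methoxymethoxy)phenyl]prop-2-en-1-one | COc1cc(OCOC)cc(O)c1C(=O)/C=C/c1ccc(OCOC)c(-c2c(OCOC)cc3oc(-c4ccc(OCOC)cc4)cc(=O)c3c2O)c1 | intermediate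
12 | (2S)-2-[3-{5-hydroxy-7-(methoxymethoxy)-2-[4-(methoxymethoxy)phenyl]-4-oxo-4H-chromen-6-yl}-4-(methoxymethoxy)phenyl]-5-methoxy-7-(methoxymethoxy)-2,3-dihydro-4H-chromen-4-one | COc1cc(OCOC)cc2c1C(=O)C[C@@H](c1ccc(OCOC)c(-c3c(OCOC)cc4oc(-c5ccc(OCOC)cc5)cc(=O)c4c3O)c1)O2 | intermediate
13 | 5,7-dihydroxy-6-{2-hydroxy-5-[(2S)-7-hydroxy-5-methoxy-4-oxo-3,4-dihydro-2H-chromen-2-yl]phenyl}-2-(4-hydroxyphenyl)-4H-chromen-4-one | COc1cc(O)cc2c1C(=O)C[C@@H](c1ccc(O)c(-c3c(O)cc4oc(-c5ccc(O)cc5)cc(=O)c4c3O)c1)O2 | target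

**Totals**
Total step count: 8. Longest linear sequence: 6 steps (steps 1, 2, 4, 6, 7, 8 from apigenin).

**Steps most likely to fail**

Step 7 (proposed new method). The enantioselectivity, the facial sense and the resistance of the product to catalyst-mediated retro-Michael racemisation are all untested, and the chelated flavone 5-OH may hold back part of the catalyst. The fallback uses known chemistry only, sets out from compound 11 and comes back at compound 12. Chalcone 11 is cyclised without induction by the classical base-mediated ring closure (NaOAc, EtOH, reflux) to racemic 2-[3-{5-hydroxy-7-(methoxymethoxy)-2-[4-(methoxymethoxy)phenyl]-4-oxo-4H-chromen-6-yl}-4-(methoxymethoxy)phenyl]-5-methoxy-7-(methoxymethoxy)-2,3-dihydro-4H-chromen-4-one F1. The enantiomers are separated by preparative supercritical-fluid chromatography on an amylose tris(3,5-dimethylphenylcarbamate) phase, giving 12 and the (2R)-enantiomer F2. F2 is returned to the NaOAc/EtOH treatment, where it re-equilibrates through 11 to F1, so no material is lost.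

Step 4. The coupling builds a tri-ortho-substituted biaryl on an electron-rich ortho-iodophenol, and the ortho-alkoxy boronate made in the flask can protodeboronate before it couples. The fallback replaces the basic boron coupling by a base-free Stille coupling, sets out from compounds 5 and 3 and comes back at compound 7. Bromide 5 is stannylated (Me3SnSnMe3, Pd(PPh3)4, toluene, 110 °C) to 4-(methoxymethoxy)-3-(trimethylstannyl)benzaldehyde F3. F3 is then coupled with iodide 3 under copper-assisted conditions (Pd(PPh3)4, CuI, CsF, DMF, 45 °C) to give 7.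

Step 8. The free 4'-hydroxyphenyl group can assist acid-mediated opening of the benzylic C2–O1 bond, which would erode the ee, and four MOM ethers must all be cleaved. The fallback avoids protic acid by trans-protection to labile silyl ethers, sets out from compound 12 and comes back at compound 13. TMSOTf and 2,2'-bipyridyl in MeCN at 0 °C convert the four aryl MOM ethers into the (2S)-5-methoxy-7-(trimethylsilyloxy)-2-[3-{5-hydroxy-7-(trimethylsilyloxy)-2-[4-(trimethylsilyloxy)phenyl]-4-oxo-4H-chromen-6-yl}-4-(trimethylsilyloxy)phenyl]-2,3-dihydro-4H-chromen-4-one F4. Addition of water at rt and neutral pH hydrolyses F4 to 13; any transient silylation of the chelated 5-OH is reversed in the same hydrolysis.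

**Further compounds**
F1 | step 7 | racemic 2-[3-{5-hydroxy-7-(methoxymethoxy)-2-[4-(methoxymethoxy)phenyl]-4-oxo-4H-chromen-6-yl}-4-(methoxymethoxy)phenyl]-5-methoxy-7-(methoxymethoxy)-2,3-dihydro-4H-chromen-4-one | COc1cc(OCOC)cc2c1C(=O)CC(c1ccc(OCOC)c(-c3c(OCOC)cc4oc(-c5ccc(OCOC)cc5)cc(=O)c4c3O)c1)O2
F2 | step 7 | (2R)-2-[3-{5-hydroxy-7-(methoxymethoxy)-2-[4-(methoxymethoxy)phenyl]-4-oxo-4H-chromen-6-yl}-4-(methoxymethoxy)phenyl]-5-methoxy-7-(methoxymethoxy)-2,3-dihydro-4H-chromen-4-one | COc1cc(OCOC)cc2c1C(=O)C[C@H](c1ccc(OCOC)c(-c3c(OCOC)cc4oc(-c5ccc(OCOC)cc5)cc(=O)c4c3O)c1)O2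
F3 | step 4 | 4-(methoxymethoxy)-3-(trimethylstannyl)benzaldehyde | O=Cc1ccc(OCOC)c([Sn](C)(C)C)c1
F4 | step 8 | (2S)-5-methoxy-7-(trimethylsilyloxy)-2-[3-{5-hydroxy-7-(trimethylsilyloxy)-2-[4-(trimethylsilyloxy)phenyl]-4-oxo-4H-chromen-6-yl}-4-(trimethylsilyloxy)phenyl]-2,3-dihydro-4H-chromen-4-one | COc1cc(O[Si](C)(C)C)cc2c1C(=O)C[C@@H](c1ccc(O[Si](C)(C)C)c(-c3c(O[Si](C)(C)C)cc4oc(-c5ccc(O[Si](C)(C)C)cc5)cc(=O)c4c3O)c1)O2
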